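## Retrosynthetic overview

1. Numbering: benzofuranone O1, C2, C3, C3a, C4–C7, C7a (ring A = benzene, ring B = furanone), side chain C1′–C12′. The C2–OH is released last from the PMB ketal 19, and the C2–C1′ bond comes from a Tsuji–Trost asymmetric allylic alkylation of the racemic core 11 with side-chain acetate 17, which sets C2.
2. Core 11 comes from the acyclic acid 6 by an aryne relay (key step): Br–Li exchange and loss of LiF give a 3-oxy-aryne (C3a≡C4), MeLi adds at C4, and the C3a–Li closes ring B on the tethered carboxylate, forming C3–C3a.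
3. Enabling feature: the contiguous triad on ring A (C7a–O1, C3a–C3(=O), C4–CH3) is the pattern left by nucleophile/electrophile addition across an aryne polarised by the neighbouring ether oxygen O1, and O1–C2–C3 of ring B holds the electrophilic C3 at five-ring distance from C3a.
4. Side chain 17 comes from geranyl acetate 12 by allylic oxidation at C8′, Keck allylation (sets C8′) and cross-metathesis to the prenyl end; the acetate of 12 is kept as the leaving group for the coupling.
5. Ring order: ring A is bought (in 1); ring B is the only ring made, in step 5.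

Key step: step 5

Remark on the chemistry: the C2 hemiketal can epimerise by ring opening to the 2-hydroxyaryl 1,2-dione; it is assumed to hold its configuration at neutral pH, so C2 is carried as a PMB ketal and freed only in the last step at pH 7.

## Route

Step 1
Reactants: 1 3-bromo-2-fluorophenol; 2 methyl bromoacetate
Product: 3 methyl 2-(3-bromo-2-fluorophenoxy)acetate
Conditions: K2CO3, acetone, reflux
Reagents that add atoms: none
Why: Williamson ether synthesis, in which the acidic halophenol is O-alkylated by the activated primary bromide.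

Step 2
Reactants: 3 methyl 2-(3-bromo-2-fluorophenoxy)acetate
Product: 4 rac-methyl 2-bromo-2-(3-bromo-2-fluorophenoxy)acetate
Conditions: NBS (1.05 equiv), AIBN (5 mol %), PhCF3, 85 °C
Reagents that add atoms: N-bromosuccinimide, O=C1CCC(=O)N1Br
Why: Wohl–Ziegler radical bromination should be selective for the C–H flanked by the aryloxy oxygen and the ester (captodative radical), since the halogenated arene has no benzylic hydrogen and is deactivated.

Step 3
Reactants: 4 rac-methyl 2-bromo-2-(3-bromo-2-fluorophenoxy)acetate
Product: 5 rac-methyl 2-(3-bromo-2-fluorophenoxy)-2-[(4-methoxybenzyl)oxy]acetate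
Conditions: 4-methoxybenzyl alcohol, K2CO3, 4 Å MS, MeCN, 0 °C → rt
Reagents that add atoms: 4-methoxybenzyl alcohol, COc1ccc(CO)cc1
Why: nucleophilic substitution of an α-halo ether by the alcohol should give the mixed O,O-acetal, which puts C2 at the ketal oxidation level; C2 is racemic here, which is harmless because it is planarised in step 10.

Step 4
Reactants: 5 rac-methyl 2-(3-bromo-2-fluorophenoxy)-2-[(4-methoxybenzyl)oxy]acetate
Product: 6 rac-2-(3-bromo-2-fluorophenoxy)-2-[(4-methoxybenzyl)oxy]acetic acid
Conditions: LiOH·H2O, THF/H2O, 0 °C → rt; then 1 M HCl, 0 °C, pH 3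
Reagents that add atoms: lithium hydroxide, [Li+].[OH-]
Why: ester saponification leaves the acetal and the aryl halides untouched and provides the carboxylic acid, whose lithium salt is an acyl donor that tolerates alkyllithiums at low temperature.

Step 5
Reactants: 6 rac-2-(3-bromo-2-fluorophenoxy)-2-[(4-methoxybenzyl)oxy]acetic acid
Product: 11 rac-2-[(4-methoxybenzyl)oxy]-4-methylbenzofuran-3(2H)-one, via fluoroaryllithium 7 (not isolated), via aryne 8 (not isolated), via aryllithium 9 (not isolated), via gem-diolate 10 (not isolated)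
Conditions: MeLi (1.0 equiv), THF, −78 °C; n-BuLi (1.05 equiv), −78 °C; MeLi (3 equiv), −78 → −20 °C; AcOH, −78 °C
Reagents that add atoms: methyllithium, C[Li]
Why: Proposed new method: after the carboxylate is formed, Br–Li exchange at C4 gives 7, which should lose LiF on warming to give the 3-oxy-aryne 8 (C3a≡C4); MeLi adds at C4 to give 9, whose C3a–Li attacks the tethered lithium carboxylate to give gem-diolate 10, and this becomes the C3 ketone on acidic quench. The closest known reaction types are the three-component couplings in which an organolithium or Grignard reagent adds to a 3-alkoxybenzyne and the ortho-metallated aryl ether so formed is trapped by CO2 or another carbon electrophile, and the Parham cyclisation of aryllithiums onto lithium carboxylates; here the two are merged by tethering the electrophile to the directing oxygen. Ring B is closed by a 5-exo-trig anionic acylation that forms the C3–C3a bond. No stereocentre is created, since C2 stays racemic and is set in step 10. The step needs methyl delivery to C4 only and use of the carboxylate only by C3a–Li: the inductively withdrawing O1 on C7a distorts the aryne so that the nucleophile enters at the distal carbon C4 and the carbanion develops at C3a next to oxygen, and a lithium carboxylate resists MeLi below −20 °C while sitting within five-ring reach of C3a–Li. The acetal C–H and the PMB ether should not be deprotonated by MeLi at these temperatures.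

Step 6
Reactants: 12 geranyl acetate
Product: 13 (2E,6E)-8-hydroxy-3,7-dimethylocta-2,6-dien-1-yl acetate
Conditions: SeO2 (0.1 equiv), t-BuOOH (70% aq., 3 equiv), salicylic acid (0.1 equiv), CH2Cl2, rt
Reagents that add atoms: selenium dioxide (catalytic oxygen carrier), O=[Se]=O; tert-butyl hydroperoxide (terminal oxidant), CC(C)(C)OO
Why: SeO2 allylic oxidation (ene reaction, then [2,3]-sigmatropic shift) should be selective for the (E)-methyl group of the terminal trisubstituted alkene, because the other alkene is deactivated by the allylic acetate.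

Step 7
Reactants: 13 (2E,6E)-8-hydroxy-3,7-dimethylocta-2,6-dien-1-yl acetate
Product: 14 (2E,6E)-3,7-dimethyl-8-oxoocta-2,6-dien-1-yl acetate
Conditions: MnO2 (activated, excess), CH2Cl2, rt
Reagents that add atoms: none
Why: MnO2 oxidation is selective for the primary allylic alcohol and should give the enal without touching the acetate or the alkene geometry.

Step 8
Reactants: 14 (2E,6E)-3,7-dimethyl-8-oxoocta-2,6-dien-1-yl acetate
Product: 16 (2E,6E,8R)-8-hydroxy-3,7-dimethylundeca-2,6,10-trien-1-yl acetate, via stannyl ether 15 (not isolated)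
Conditions: allylSnBu3, (R)-BINOL (10 mol %), Ti(OiPr)4 (10 mol %), 4 Å MS, CH2Cl2, −20 °C; aq. NaHCO3
Reagents that add atoms: allyltributylstannane, C=CC[Sn](CCCC)(CCCC)CCCC
Why: Keck asymmetric allylation, in which the (R)-BINOL–titanium Lewis acid should direct 1,2-allyl transfer to the Re face of the enal and so set C8′ as (R) by catalyst control; the sense is assigned by analogy and is to be confirmed by Mosher ester analysis.

Step 9
Reactants: 16 (2E,6E,8R)-8-hydroxy-3,7-dimethylundeca-2,6,10-trien-1-yl acetate
Product: 17 (2E,6E,8R)-8-hydroxy-3,7,11-trimethyldodeca-2,6,10-trien-1-yl acetate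
Conditions: second-generation Grubbs catalyst (5 mol %), 2-methyl-2-butene/CH2Cl2, 40 °C
Reagents that add atoms: 2-methyl-2-butene, CC=C(C)C
Why: olefin cross-metathesis, in which only the monosubstituted alkene should engage the ruthenium carbene and be capped by excess 2-methyl-2-butene as the prenyl terminus, while the trisubstituted alkenes and the C8′ carbinol stay untouched.

Step 10
Reactants: 11 rac-2-[(4-methoxybenzyl)oxy]-4-methylbenzofuran-3(2H)-one; 17 (2E,6E,8R)-8-hydroxy-3,7,11-trimethyldodeca-2,6,10-trien-1-yl acetate
Product: 19 (2R)-2-[(2E,6E,8R)-8-hydroxy-3,7,11-trimethyldodeca-2,6,10-trien-1-yl]-2-[(4-methoxybenzyl)oxy]-4-methylbenzofuran-3(2H)-one, via cesium enolate 18 (not isolated)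
Conditions: Pd2(dba)3·CHCl3 (2.5 mol %), (1R,2R)-N,N′-bis[2-(diphenylphosphino)benzoyl]cyclohexane-1,2-diamine (7.5 mol %), Cs2CO3, toluene, rt
Reagents that add atoms: none
Why: Tsuji–Trost asymmetric allylic alkylation, in which Cs2CO3 converts 11 into the planar aromatic enolate 18, which should attack the unsubstituted terminus of the π-allylpalladium from 17 (linear, E retained) inside the chiral ligand pocket, so that C2 is set by catalyst control; (R) is expected with the (R,R)-ligand, and the (S,S)-ligand is used if a first run shows the opposite sense.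

Step 11
Reactants: 19 (2R)-2-[(2E,6E,8R)-8-hydroxy-3,7,11-trimethyldodeca-2,6,10-trien-1-yl]-2-[(4-methoxybenzyl)oxy]-4-methylbenzofuran-3(2H)-one
Product: 20 (2R)-2-hydroxy-2-[(2E,6E,8R)-8-hydroxy-3,7,11-trimethyldodeca-2,6,10-trien-1-yl]-4-methylbenzofuran-3(2H)-one
Conditions: DDQ (1.3 equiv), CH2Cl2/pH 7 phosphate buffer, 0 °C, dark
Reagents that add atoms: none
Why: oxidative PMB ether cleavage, in which DDQ abstracts hydride from the benzylic CH2 and water releases 4-methoxybenzaldehyde, so the C2–O bond is never broken and the (R)-hemiketal should be freed with retention at neutral pH.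

## Compound list

1 | 3-bromo-2-fluorophenol | Oc1cccc(Br)c1F | starting material
2 | methyl bromoacetate | COC(=O)CBr | starting material
3 | methyl 2-(3-bromo-2-fluorophenoxy)acetate | COC(=O)COc1cccc(Br)c1F | intermediate
4 | rac-methyl 2-bromo-2-(3-bromo-2-fluorophenoxy)acetate | COC(=O)C(Br)Oc1cccc(Br)c1F | intermediate
5 | rac-methyl 2-(3-bromo-2-fluorophenoxy)-2-[(4-methoxybenzyl)oxy]acetate | COC(=O)C(OCc1ccc(OC)cc1)Oc1cccc(Br)c1F | intermediate
6 | rac-2-(3-bromo-2-fluorophenoxy)-2-[(4-methoxybenzyl)oxy]acetic acid | OC(=O)C(OCc1ccc(OC)cc1)Oc1cccc(Br)c1F | intermediate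
7 | lithium 2-(2-fluoro-3-lithiophenoxy)-2-[(4-methoxybenzyl)oxy]acetate (fluoroaryllithium, not isolated) | [Li+].[O-]C(=O)C(OCc1ccc(OC)cc1)Oc1cccc([Li])c1F | intermediate
8 | lithium 2-(2,3-didehydrophenoxy)-2-[(4-methoxybenzyl)oxy]acetate (aryne, not isolated) | [Li+].[O-]C(=O)C(OCc1ccc(OC)cc1)OC1=CC=CC#C1 | intermediate
9 | lithium 2-(2-lithio-3-methylphenoxy)-2-[(4-methoxybenzyl)oxy]acetate (aryllithium, not isolated) | [Li+].[O-]C(=O)C(OCc1ccc(OC)cc1)Oc1cccc(C)c1[Li] | intermediate
10 | dilithium 2-[(4-methoxybenzyl)oxy]-4-methyl-2H-benzofuran-3,3-diolate (gem-diolate, not isolated) | [Li+].[Li+].[O-]C1([O-])C(OCc2ccc(OC)cc2)Oc2cccc(C)c21 | intermediate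
11 | rac-2-[(4-methoxybenzyl)oxy]-4-methylbenzofuran-3(2H)-one | O=C1C(OCc2ccc(OC)cc2)Oc2cccc(C)c21 | intermediate
12 | geranyl acetate, (2E)-3,7-dimethylocta-2,6-dien-1-yl acetate | CC(C)=CCC/C(C)=C/COC(C)=O | starting material
13 | (2E,6E)-8-hydroxy-3,7-dimethylocta-2,6-dien-1-yl acetate | OC/C(C)=C/CC/C(C)=C/COC(C)=O | intermediate
14 | (2E,6E)-3,7-dimethyl-8-oxoocta-2,6-dien-1-yl acetate | O=C/C(C)=C/CC/C(C)=C/COC(C)=O | intermediate
15 | (2E,6E,8R)-3,7-dimethyl-8-[(tributylstannyl)oxy]undeca-2,6,10-trien-1-yl acetate (stannyl ether, not isolated) | C=CC[C@@H](O[Sn](CCCC)(CCCC)CCCC)/C(C)=C/CC/C(C)=C/COC(C)=O | intermediate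
16 | (2E,6E,8R)-8-hydroxy-3,7-dimethylundeca-2,6,10-trien-1-yl acetate | C=CC[C@@H](O)/C(C)=C/CC/C(C)=C/COC(C)=O | intermediate
17 | (2E,6E,8R)-8-hydroxy-3,7,11-trimethyldodeca-2,6,10-trien-1-yl acetate | CC(C)=CC[C@@H](O)/C(C)=C/CC/C(C)=C/COC(C)=O | intermediate
18 | cesium 2-[(4-methoxybenzyl)oxy]-4-methylbenzofuran-3-olate (cesium enolate, not isolated) | [Cs+].[O-]c1c(OCc2ccc(OC)cc2)oc2cccc(C)c12 | intermediate
19 | (2R)-2-[(2E,6E,8R)-8-hydroxy-3,7,11-trimethyldodeca-2,6,10-trien-1-yl]-2-[(4-methoxybenzyl)oxy]-4-methylbenzofuran-3(2H)-one | CC(C)=CC[C@@H](O)/C(C)=C/CC/C(C)=C/C[C@@]1(OCc2ccc(OC)cc2)Oc2cccc(C)c2C1=O | intermediate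
20 | (2R)-2-hydroxy-2-[(2E,6E,8R)-8-hydroxy-3,7,11-trimethyldodeca-2,6,10-trien-1-yl]-4-methylbenzofuran-3(2H)-one | CC(C)=CC[C@@H](O)/C(C)=C/CC/C(C)=C/C[C@@]1(O)Oc2cccc(C)c2C1=O | target

## Step count and risks

Total step count: 11. Longest linear sequence: 7 steps (steps 1–5, 10, 11); the side-chain branch is steps 6–9.

Steps most likely to fail:

Step 5 (proposed new method). The aryne may be captured by the tethered carboxylate oxygen, by the PMB arene or by a second aryllithium before MeLi reaches C4. MeLi may also attack the carboxylate, or the C3a–Li may be protonated before ring closure. The fallback uses known chemistry with the methyl group bought in place; it sets out from methyl bromoacetate 2 and returns at 11. Compound 2 O-alkylates commercial 2-bromo-3-methylphenol (K2CO3, acetone) to give methyl 2-(2-bromo-3-methylphenoxy)acetate F1. Me(MeO)NH·HCl with i-PrMgCl converts this into 2-(2-bromo-3-methylphenoxy)-N-methoxy-N-methylacetamide F2. A Parham cyclisation (t-BuLi, THF, −78 °C) closes the same C3–C3a bond to give 4-methylbenzofuran-3(2H)-one F3. CuBr2 (EtOAc/CHCl3, reflux) then gives rac-2-bromo-4-methylbenzofuran-3(2H)-one F4, and 4-methoxybenzyl alcohol with K2CO3 converts this into 11.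

Step 10. Facial selectivity at C2 may be poor, the enolate may attack the substituted allyl terminus, E geometry may erode by π–σ–π isomerisation, or the trisubstituted allylic acetate may ionise slowly. The fallback replaces the π-allyl chemistry by an ion-pair-controlled alkylation; it sets out from 17 and returns at 19. K2CO3 in MeOH removes the acetate to give (2E,6E,8R)-3,7,11-trimethyldodeca-2,6,10-triene-1,8-diol F5. MsCl, LiCl and 2,4,6-collidine in DMF at 0 °C should convert only the primary allylic hydroxyl, giving (5R,6E,10E)-12-chloro-2,6,10-trimethyldodeca-2,6,10-trien-5-ol F6. Compound 11 is then alkylated with F6 under chiral phase-transfer catalysis (an N-(9-anthracenylmethyl) cinchona alkaloid ammonium bromide, CsOH·H2O, toluene, −40 °C; the pseudoenantiomer of the catalyst is chosen to give (R) at C2), which can only give the linear product.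

Step 11. Hydride abstraction from the electron-poor ketal PMB ether may be slow, the C8′ allylic alcohol may be oxidised, or the freed hemiketal may epimerise by ring–chain tautomerism. The fallback avoids any protecting group on the C2 oxygen and introduces that oxygen last; it sets out from 17 and returns at 20. 4-Methylbenzofuran-3(2H)-one F3 (made as in the first fallback) is mono-allylated at C2 with 17 (Pd(PPh3)4, Cs2CO3, THF). This gives 2-[(2E,6E,8R)-8-hydroxy-3,7,11-trimethyldodeca-2,6,10-trien-1-yl]-4-methylbenzofuran-3(2H)-one F7 as a mixture of C2 epimers. Its sodium enolate (NaHMDS, THF, −78 °C) is hydroxylated with an enantiopure (camphorsulfonyl)oxaziridine (reagent-controlled enolate hydroxylation) and quenched cold with AcOH to give 20 directly.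

Further compounds

F1 | step 5 | methyl 2-(2-bromo-3-methylphenoxy)acetate | COC(=O)COc1cccc(C)c1Br
F2 | step 5 | 2-(2-bromo-3-methylphenoxy)-N-methoxy-N-methylacetamide | CON(C)C(=O)COc1cccc(C)c1Br
F3 | step 5 | 4-methylbenzofuran-3(2H)-one | O=C1COc2cccc(C)c21
F4 | step 5 | rac-2-bromo-4-methylbenzofuran-3(2H)-one | O=C1C(Br)Oc2cccc(C)c21
F5 | step 10 | (2E,6E,8R)-3,7,11-trimethyldodeca-2,6,10-triene-1,8-diol | CC(C)=CC[C@@H](O)/C(C)=C/CC/C(C)=C/CO
F6 | step 10 | (5R,6E,10E)-12-chloro-2,6,10-trimethyldodeca-2,6,10-trien-5-ol | CC(C)=CC[C@@H](O)/C(C)=C/CC/C(C)=C/CCl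
F7 | step 11 | 2-[(2E,6E,8R)-8-hydroxy-3,7,11-trimethyldodeca-2,6,10-trien-1-yl]-4-methylbenzofuran-3(2H)-one (both C2 epimers) | CC(C)=CC[C@@H](O)/C(C)=C/CC/C(C)=C/CC1Oc2cccc(C)c2C1=O
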